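Every mole of substrate charged stays on the books, so at any hour the substrate left, the target and the rest (two intermediates, two side products) add up to the charge.

the same everywhere: third reagent 0.475 M

|  | substrate | partner | second reagent | temperature | remark | time |
|---|---|---|---|---|---|---|
| teal | 0.50 M | 0.60 M | 0.37 M | 30 °C | run made earlier |  |
| ochre | 0.50 M | 0.60 M | 0.83 M | 42 °C | run made earlier |  |
| blue | 0.75 M | 0.60 M | 0.55 M | 30 °C | run made earlier |  |
| north-west | 0.50 M | 0.600 M | 0.550 M | 50 °C |  | 40 h |
| south | 0.50 M | 0.600 M | 0.550 M | 35 °C |  | 40 h |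

| run | time / h | target / % | substrate / % |
|---|---|---|---|
| teal | 8.00 | 1.6 | 82.3 |
| teal | 15.0 | 6.2 | 71.2 |
| teal | 20.0 | 7.9 | 64.4 |
| teal | 40.0 | 19.3 | 46.9 |
| teal | 72.0 | 28.0 | 31.0 |
| teal | 120 | 33.8 | 19.1 |
| ochre | 6.00 | 8.1 | 54.7 |
| ochre | 12.0 | 13.4 | 33.1 |
| ochre | 20.0 | 17.6 | 19.2 |
| ochre | 25.0 | 19.6 | 13.1 |
| ochre | 30.0 | 21.0 | 10.7 |
| ochre | 40.0 | 22.6 | 4.9 |
| blue | 10.0 | 3.1 | 77.2 |
| blue | 25.0 | 11.9 | 57.0 |
| blue | 60.0 | 23.6 | 35.6 |
| blue | 72.0 | 24.4 | 31.4 |
| blue | 120 | 29.8 | 22.4 |

(each reading ± 0.5 percentage points)

- steps under discussion: substrate + second reagent -> side product A; second reagent + intermediate A -> intermediate B; substrate + partner -> intermediate A; third reagent + intermediate B -> target; intermediate B -> side product B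

1. the flask that comes out highest in amount of target, in percent of the substrate charged, or "all alike" when all lie within 1.5 percentage points (north-west / south / all alike)
2. target at the end, in percent of the substrate charged, north-west
3. target at the end, in percent of the substrate charged, south

I kept two lines of that ledger. The first was turnovers, ln(charge/left). Teal and blue, both at 30 °C, began at 0.0243 h⁻¹ and 0.0259 h⁻¹ despite different second reagent, so I charged ochre's 0.101 h⁻¹, a factor of 3.89 over blue, to its bath at 42 °C, though ochre also held more second reagent than blue. Spread evenly over the degrees, that made the 40 h of south worth 70.4 h at 30 °C. Blue, with south's second reagent but more substrate, had 31.4% left at 72.0 h. The same hours in north-west came to 384 h, well past blue's last reading, so I booked north-west's substrate as converted, as an estimate.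

The second line was target per substrate lost. Blue read 35.6% at 72.0 h, the yield on conversion, and ochre read 23.8% at its last.

So my south closed at 24.4% target, and my north-west, on ochre's yield, at 23.8%. They stood 0.60 percentage points apart, and I expected all alike.

The forecast gave 23.5% for north-west and 26% for south, higher than my south, and chose south: “South is slightly ahead”.

The flasks gave 24.6% in north-west and 24.1% in south: all alike.

    substrate + second reagent → side product A (k = 1.10 × 10⁻⁵ M⁻¹ s⁻¹, Ea = 85.0 kJ mol⁻¹)
    second reagent + intermediate A → intermediate B (k = 3.10 × 10⁻⁴ M⁻¹ s⁻¹, Ea = 67.0 kJ mol⁻¹)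
    substrate + partner → intermediate A (k = 1.20 × 10⁻⁵ M⁻¹ s⁻¹, Ea = 68.0 kJ mol⁻¹)
    third reagent + intermediate B → target (k = 9.70 × 10⁻⁵ M⁻¹ s⁻¹, Ea = 73.0 kJ mol⁻¹)
    intermediate B → side product B (k = 2.40 × 10⁻⁵ s⁻¹, Ea = 111 kJ mol⁻¹)
    (constants at 35 °C)

South had 27.0% of its substrate left at 40.0 h, so the yield on conversion from blue books 26.0% of target against the 24.1% it held. Its own ratio then was 33.0%, with 2.17% in intermediate A and 2.61% in intermediate B. The same south read at 3.0 d had 14% of its substrate left, so the ledger books 30.6% of target there, and that flask held 30.8%.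

Readings and results were computed with constants of no real substance; the scatter is artificial.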